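The constants were chosen freely.

The closed flask (south), the continuous tank (east) and the dosed flask (west) take the same charge and differ in how long starting material meets catalyst.

| flask | starting material | free catalyst | time | remark |
|---|---|---|---|---|
| south | 1.5 M | 2 mol% | 2.0 min | everything together in a closed stirred flask, run for 2.0 min |
| east | 1.5 M | 2 mol% |  | a single well-mixed tank run continuously and read at steady state, 2.0 min in it on average |
| west | 1.5 M (fed, over 1.00 min) | 2 mol% | 2.0 min | a stirred flask in which starting material is dosed at a steady rate over 1.00 min without added volume, worked up at 2.0 min |

- the set-up with the highest amount of target at the outlet or at the end, in percent of the starting material put in ("none" if the first two lie within 2 percentage points) (south / east / west / none)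
- amount of target at the outlet or at the end, in percent of the starting material put in, south
- amount of target at the outlet or at the end, in percent of the starting material put in, east
- amount of target at the outlet or at the end, in percent of the starting material put in, west

- the stated concentrations are those of everything mixed, before any reaction; amounts are the same in each set-up
- the feed brings no volume worth counting
- run time (south): 2.0 min

    starting material + free catalyst → catalyst intermediate (k1 = 0.317 /M/s)
    target ⇌ isomer of the product (K2 = 0.673, k2 = 4.06 × 10⁻⁴ /s)
    free catalyst + target → spent catalyst (k3 = 0.00210 /M/s)
    catalyst intermediate → free catalyst + target (k4 = 25.0 /s)

My own reckoning climbs a ladder of times. The catalyst intermediate falls apart first, with a half-life of 0.0277 s, far shorter than the 1.2 min half-life of starting material under the charged catalyst. Free catalyst is therefore the resting state, and starting material decays pseudo-first-order. This gives 1.14 for south: the contact number, the rate constant of step 1 times the charged catalyst times the time. South's first round converts 68.1 %.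

Next comes the catalyst, whose half-life against target at full charge is 3.67 min, longer than the run but of its order. Slowest is target's own loss, with forward half-lives of 28 min to isomer and 180 min to spent catalyst, both long against the run.

So the first answer goes back in. South's first-round target costs 15.3 % of the catalyst by the end. That loss grows about as the square of time, so its mean is the end value divided by 3, and the contact number becomes 1.08. South then converts 66.1 %, and after isomer, target stands at 64.2 %.

East's first round converts 53.3 %. Its catalyst is cut by the steady target to a contact number of 0.950, which gives target at 46.5 %. West, with south's corrected number spread over the dosing, keeps 44.9 % of starting material, which leaves 55.1 % for target and isomer together.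

The forecast names south, with 64.2 % in south, 46.6 % in east and 54.3 % in west, on the grounds that “conversion is set by how long the starting material spends with the catalyst”.

The simulation gives south as best, with 63.6 % in south, 46.6 % in east and 54.0 % in west.

In south, the half-life of starting material under the charged catalyst, 1.2 min, is shorter than the run of 2.0 min, and the corrected contact number puts 33.9 % of starting material at the end, where south holds 34 %. In the neighbour of south charged with 0.60 M of starting material at the same loading, the catalyst falls with the charge, the contact number drops to 0.456, its exponential leaves 63.4 %, and that flask holds 64 %.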